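## The problem

The target is epiafzelechin 3-O-gallate joined through C4 (β) to C6' of epicatechin 3-O-gallate (primes mark the lower unit). Two chroman systems are held by one C(sp3)–C(sp2) bond. That bond must end at C6', although C8' is the more nucleophilic position of a 5,7-dioxygenated flavan. There are five stereocentres. C2' and C3' are those of (−)-epicatechin. C2 and C3 (cis) and C4 (trans to the C3 oxygen) must be made, and once C2 and C3 sit in a six-membered ring they can steer a nucleophile at C4 to the opposite face, as ring C does in the natural series. The fragile features are the interflavan C4–C6' bond (acid-labile once upper ring A exists), the easily ionised para-oxyphenyl benzylic C2–O bond, eleven oxidisable phenols and two gallate esters that tolerate neither strong base nor organometallics. The enabling feature is that upper ring A is a phloroglucinol, symmetric about the C4a···C7 axis. Its carbons C4a–C5–C6–C7–C8–C8a map onto a C4-bound 3,5-dioxo ester, so the ring can be closed last by a C4a–C8a Claisen bond, and either new ortho hydroxyl can then become O1.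

## Retrosynthesis

**End game (29 ← 28 ← 27 ← 25 ← 24).** Thirteen benzyl C–O bonds and the C8'–Br bond of 28 are cut by hydrogenolysis, so every oxidisable phenol stays masked until the last step. The two ester C–O bonds are cut next, giving diol 27; both gallates go on together and late because they would not survive the anionic chemistry. Diol 27 comes from bis-acetal 25 and this from diphenol 24 by benzylation. The forward steps need only phenol-versus-alcohol selectivity.

**O1–C2 (24 ← 23).** The pyran ring is opened at the benzylic C–O bond to triphenol 23. Because ring A is symmetric, either ortho hydroxyl can close. The forward step is a Mitsunobu substitution with inversion, so 23 must carry the C2-epimeric (anti) alcohol. Cutting O1–C8a instead would need an aryl leaving group that a phloroglucinol does not offer.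

**C4a–C8a (23 ← 22 ← 20), the key cut.** Ring A is taken apart between C4a and C8a to the open 3,5-dioxo ester 20. This removes a whole aromatic ring and leaves a chain in which no stereocentre is α to a carbonyl. The forward Claisen must win against pyrone formation and needs heat, which fixes the protecting groups: MOM on both C3 oxygens, TBS on C2–O, benzyl on phenols.

**C5–C6 (20 ← 17 + 18).** The dioxo ester is cut to Weinreb amide 17 and methyl acetoacetate 18. The dianion of 18 brings four of the six ring-A carbons in one step.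

**Adjusting C2 (17 ← 16 ← 15 ← 14 ← 13).** No skeletal bond is cut. Amide 14 is the opened form of lactone 13, in which C2 has the configuration needed for the lactone but the wrong one for the Mitsunobu closure. Oxidation to ketone 15 and chelation-controlled reduction to 16 invert it. The α-MOM ether was chosen because it chelates.

**C4–C6' (13 ← 10 + 5).** The interflavan bond is cut to unsaturated lactone 10 and aryl iodide 5. An open-chain γ-alkoxy E-enoate would add a copper reagent anti to the γ-oxygen, which after ring closure is the unwanted 3,4-cis relationship. In the cis-5,6-disubstituted dihydropyranone 10, a surrogate of ring C, both substituents direct the aryl group to the opposite face and give 3,4-trans. The iodine at C6' of 5 fixes the 4→6 regiochemistry.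

**Lactone (10 ← 9 ← 8 ← 6).** The C4=C4a bond is cut by ring-closing metathesis to acrylate 9, the ester to alcohol 8, and the C2–C3 bond to 4-benzyloxybenzaldehyde 6 by syn-selective alkoxyallylboration. This sets C2 and C3 in one step with the two oxygens already differentiated.

**Lower unit (5 ← 4 ← 3 ← 2 ← 1).** The C–I, acetal, C–Br and benzyl bonds are removed in turn back to (−)-epicatechin 1, which supplies C2' and C3'. Bromine is placed first at the more reactive C8' as a block, so the later iodination can only occur at C6'.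

## Roads not taken

**Alternative 1:** The cut is C4a'–C4' of the lower pyran ring. The lower heterocycle would be closed onto a phloroglucinol already bound to C4 of a finished upper gallate. The forward key step is a Lewis-acid-promoted epoxide–arene alkylation in which the ring carbon ortho to the aryl ether oxygen attacks the epoxide terminus, giving A1.
- Merits: the C4-bound phloroglucinol is symmetric, so 4→6 regiochemistry is automatic and no blocking halogen is needed; the C4–aryl bond can be made by the familiar capture of a flavan C4 cation; the demanding triketide Claisen is avoided. In these respects this road is better.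
- Weak points: the Lewis acid acts on a molecule that already contains the acid-labile interflavan bond and an ester. The epoxide can rearrange or open in the 5-exo sense. C2' and C3' must be built, and the upper flavan as well.
- Comparison: the chosen plan buys C2' and C3' in 1, creates only three stereocentres, and forms all C–C bonds before the acid-labile motif exists.

**Alternative 2:** The cut is the pair C5'–C6' and C7'–C8', so lower ring A is assembled around C6'. The forward key step is a thermal benzannulation of the cyclobutenone and silyloxyalkyne type, giving A2.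
- Merits: two C–C bonds and an aromatic ring form in one neutral thermal step; the linkage position is fixed by construction; the new phenolic oxygens emerge differentiated. In bond economy and mildness it beats the chosen key step.
- Weak points: both partners are hard to reach. One is an alkynyl silyl ether on the hindered C4 of a complete, sensitive upper flavan; the other is a strained four-membered enone carrying C2' and C3'. All five stereocentres must be created.
- Comparison: the chosen plan has a harder ring closure but much simpler precursors, a chiral-pool lower unit and a shorter overall path.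

**Alternative 3:** The cuts are C8a'–O1', C4a'–C4' and O1'–C2'. The forward key step joins a fluoride-generated aryne with a cinnamaldehyde, followed by ring opening to an ortho-quinone methide and oxa-6π closure, giving chromene A3.
- Merits: three bonds in one operation; the fastest assembly of the lower heterocycle.
- Weak points: C2' is formed as both epimers. The C3' oxygen must then be added cis to the aryl group across the chromene double bond, where hydroboration gives trans. The aryne can be attacked at either end.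
- Comparison: this road is shorter on paper but cannot deliver a single stereoisomer without separations; the chosen plan controls all five centres.

Key step: step 14

Remark: chain carbons of open intermediates are numbered as the flavan atoms they become (C2, C3, C4, C4a to C8a); 3,4,5-tris(benzyloxy)benzoyl chloride, (−)-Ipc2BOMe, allyl methoxymethyl ether, diketene and Me2BBr are taken as purchasable.

## Route

Step 1
Reactants: 1 (−)-epicatechin
Product: 2 5,7,3',4'-tetra-O-benzylepicatechin
Conditions: BnBr, K2CO3, DMF, 0 °C → rt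
Reagents that add atoms: benzyl bromide, BrCc1ccccc1
Why: Williamson etherification under carbonate ionises only the four phenols, so the secondary 3-OH stays free for later differentiation.

Step 2
Reactants: 2 5,7,3',4'-tetra-O-benzylepicatechin
Product: 3 8-bromo-5,7,3',4'-tetra-O-benzylepicatechin
Conditions: NBS (1.0 equiv), CH2Cl2, −40 → 0 °C
Reagents that add atoms: N-bromosuccinimide, O=C1CCC(=O)N1Br
Why: Electrophilic aromatic bromination; C8 is the more reactive ring-A position of 5,7-di-O-alkyl flavan-3-ols, and the bromine blocks it until the final hydrogenolysis.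

Step 3
Reactants: 3 8-bromo-5,7,3',4'-tetra-O-benzylepicatechin
Product: 4 8-bromo-5,7,3',4'-tetra-O-benzyl-3-O-(methoxymethyl)epicatechin
Conditions: MOMCl, i-Pr2NEt, Bu4NI (cat.), CH2Cl2, 0 → 40 °C
Reagents that add atoms: chloromethyl methyl ether, COCCl
Why: Acetal protection of the only hydroxyl; the MOM ether is inert to Grignard, enolate and hot alkoxide chemistry and leaves together with the upper one in step 18.

Step 4
Reactants: 4 8-bromo-5,7,3',4'-tetra-O-benzyl-3-O-(methoxymethyl)epicatechin
Product: 5 8-bromo-6-iodo-5,7,3',4'-tetra-O-benzyl-3-O-(methoxymethyl)epicatechin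
Conditions: NIS, MeCN/CH2Cl2, 0 °C → rt, dark
Reagents that add atoms: N-iodosuccinimide, O=C1CCC(=O)N1I
Why: Electrophilic iodination at C6, the only free position of the trioxygenated ring A and far more reactive than ring B; the iodide later exchanges much faster than the C8 bromide.

Step 5
Reactants: 6 4-benzyloxybenzaldehyde
Product: 8 (1R,2R)-1-(4-benzyloxyphenyl)-2-(methoxymethoxy)but-3-en-1-ol, via diisopinocampheylborinate ester 7 (not isolated)
Conditions: allyl methoxymethyl ether, s-BuLi, THF, −78 °C; (−)-Ipc2BOMe; BF3·OEt2; then 6, −78 °C; NaOH, H2O2, 0 °C → rt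
Reagents that add atoms: allyl methoxymethyl ether, C=CCOCOC
Why: Brown alkoxyallylboration; the (Z)-γ-alkoxyallylborane reacts through a chair six-membered transition state, so Z geometry gives the syn relationship, and the isopinocampheyl groups derived from (+)-α-pinene select the aldehyde face that leads to the (1R,2R) isomer. Any minor enantiomer becomes a separable diastereomer after step 8.

Step 6
Reactants: 8 (1R,2R)-1-(4-benzyloxyphenyl)-2-(methoxymethoxy)but-3-en-1-ol
Product: 9 (1R,2R)-1-(4-benzyloxyphenyl)-2-(methoxymethoxy)but-3-enyl acrylate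
Conditions: acryloyl chloride, Et3N, DMAP (cat.), CH2Cl2, −20 → 0 °C
Reagents that add atoms: acryloyl chloride, C=CC(=O)Cl
Why: Acylation of the only free (benzylic C2) hydroxyl, which thereby becomes the ring oxygen of the lactone template.

Step 7
Reactants: 9 (1R,2R)-1-(4-benzyloxyphenyl)-2-(methoxymethoxy)but-3-enyl acrylate
Product: 10 (5R,6R)-6-(4-benzyloxyphenyl)-5-(methoxymethoxy)-5,6-dihydro-2H-pyran-2-one
Conditions: second-generation Grubbs catalyst RuCl2(=CHPh)(PCy3)(H2IMes) (5 mol %), CH2Cl2, 40 °C
Reagents that add atoms: none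
Why: Ring-closing metathesis of an acrylate with a terminal alkene, driven by loss of ethylene; the two stereocentres are untouched and end up cis on the ring.

Step 8
Reactants: 5 8-bromo-6-iodo-5,7,3',4'-tetra-O-benzyl-3-O-(methoxymethyl)epicatechin; 10 (5R,6R)-6-(4-benzyloxyphenyl)-5-(methoxymethoxy)-5,6-dihydro-2H-pyran-2-one
Product: 13 (4R,5R,6R)-4-aryl-5-(methoxymethoxy)-6-(4-benzyloxyphenyl)tetrahydropyran-2-one (aryl = C6 of the protected 8-bromoepicatechin unit), via arylmagnesium chloride 11 (not isolated), via trimethylsilyl ketene acetal 12 (not isolated)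
Conditions: 5, i-PrMgCl·LiCl, THF, −20 °C; then CuBr·SMe2 (0.3 equiv), Me3SiCl, 10, −78 → −30 °C; aq. NH4Cl, dil. HCl
Reagents that add atoms: none
Why: Iodine–magnesium exchange is selective for the C6 iodide over the C8 bromide, which fixes the 4→6 linkage. The copper-catalysed, Me3SiCl-accelerated 1,4-addition to the unsaturated lactone is axial on the half-chair with 6-aryl equatorial and 5-OMOM axial, so the aryl group enters anti to both substituents and C4 is set trans to the C3 oxygen.

Step 9
Reactants: 13 (4R,5R,6R)-4-aryl-5-(methoxymethoxy)-6-(4-benzyloxyphenyl)tetrahydropyran-2-one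
Product: 14 syn-hydroxy Weinreb amide (C2–OH syn to C3–OMOM; configuration as in 13)
Conditions: MeNH(OMe)·HCl, AlMe3, CH2Cl2, 0 °C → rt
Reagents that add atoms: N,O-dimethylhydroxylamine hydrochloride, CNOC.Cl
Why: Aluminium amide aminolysis of a lactone (Weinreb amide formation) opens the template and frees the C2 hydroxyl without touching a stereocentre.

Step 10
Reactants: 14 syn-hydroxy Weinreb amide
Product: 15 C2 aryl ketone Weinreb amide
Conditions: Dess–Martin periodinane, NaHCO3, CH2Cl2, 0 °C → rt
Reagents that add atoms: none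
Why: Dess–Martin oxidation of the benzylic alcohol under buffered, non-enolising conditions, so the neighbouring C3 centre is not epimerised.

Step 11
Reactants: 15 C2 aryl ketone Weinreb amide
Product: 16 anti-hydroxy Weinreb amide (C2 epimer of 14)
Conditions: Zn(BH4)2, Et2O, −30 → 0 °C
Reagents that add atoms: none
Why: Chelation-controlled (Cram-chelate) reduction; zinc bridges the ketone and the α-MOM oxygen and hydride enters from the side of the C3 hydrogen, giving the anti alcohol. The Weinreb amide is inert at this temperature.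

Step 12
Reactants: 16 anti-hydroxy Weinreb amide
Product: 17 C2-O-TBS Weinreb amide
Conditions: TBSOTf, 2,6-lutidine, CH2Cl2, −78 → 0 °C
Reagents that add atoms: tert-butyldimethylsilyl triflate, CC(C)(C)[Si](C)(C)OS(=O)(=O)C(F)(F)F
Why: Silylation of a hindered secondary alcohol with the silyl triflate; the TBS ether prevents hemiketal formation with the C5 ketone made next and is orthogonal to MOM, benzyl and aryl bromide.

Step 13
Reactants: 17 C2-O-TBS Weinreb amide; 18 methyl acetoacetate
Product: 20 methyl 3,5-dioxoalkanoate carrying the C4 diarylmethine with C3–OMOM and the C2-epimeric OTBS group, via dilithium dienolate 19 (not isolated)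
Conditions: 18, LiN(i-Pr)2 (2 equiv per 18), THF, 0 °C; then 17, −78 → 0 °C; aq. NH4Cl
Reagents that add atoms: none
Why: Acylation of the acetoacetate dianion at its terminal carbon by a Weinreb amide, whose chelated tetrahedral intermediate prevents over-addition; excess dianion compensates for deprotonation of the more acidic product.

Step 14
Reactants: 20 methyl 3,5-dioxoalkanoate
Product: 22 2-substituted phloroglucinol with the open C2–C3–C4 chain (C3–OMOM and C2–OTBS), via cyclohexane-1,3,5-trione 21 (not isolated)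
Conditions: t-BuOK (6 equiv), t-BuOH (10 equiv), THF (degassed, sealed), 0 → 80 °C; then AcOH, 0 °C
Reagents that add atoms: none
Why: Excess t-BuOK turns 20 into its bis-enolate (C6 and C8 deprotonated), and t-BuOH shuttles protons so that a small equilibrium share of the tautomer with the carbanion at C4a and a non-enolised ester is always present. In that tautomer C4a attacks the ester carbon C8a in a 6-(enolexo)-exo-trig Claisen (Dieckmann-type) closure, methoxide leaves, and trione 21 enolises at once to the phloroglucinolate of 22, which makes the closure irreversible. The closest known reaction is the base-mediated cyclisation of methyl 3,5-dioxohexanoate to phloroglucinol, the chemical counterpart of the polyketide synthase ring closure. One ring (upper ring A) and one bond (C4a–C8a) form and no stereocentre is created; C2, C3 and C4 are not α to a carbonyl and cannot epimerise. The selectivity needed is C- over O-acylation: with more than two equivalents of base the mono-enolate that lactonises to the 4-hydroxy-2-pyrone is not populated, and the C4a carbanion is a far better nucleophile than an enolate oxygen. Because the nucleophilic methylene is only singly activated, heating is expected to be needed, and the protecting groups (aryl benzyl ethers, MOM acetals, a secondary TBS ether, an aryl bromide without ortho hydrogen) were chosen to withstand hot alkoxide.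

Step 15
Reactants: 22 2-substituted phloroglucinol (C2–OTBS)
Product: 23 2-substituted phloroglucinol with free anti C2 hydroxyl
Conditions: HF·pyridine, pyridine, THF, 0 °C → rt
Reagents that add atoms: none
Why: Buffered fluoride cleavage of the silyl ether; MOM and benzyl ethers and the free phloroglucinol are unaffected, and no acid strong enough to ionise C2 is present.

Step 16
Reactants: 23 2-substituted phloroglucinol with free anti C2 hydroxyl
Product: 24 2,3-cis-3,4-trans 4-aryl flavan with free 5- and 7-OH and 3-OMOM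
Conditions: PPh3, DIAD, THF (high dilution), 0 °C → rt
Reagents that add atoms: none
Why: Intramolecular Mitsunobu etherification; the C2 oxyphosphonium ion is displaced by an ortho phenol (the two are equivalent by the symmetry of ring A) in a 6-exo-tet SN2 step with inversion, which turns the anti alcohol into the 2,3-cis flavan. The β-alkoxy group at C3 retards competing ionisation.

Step 17
Reactants: 24 4-aryl flavan diphenol
Product: 25 5,7-di-O-benzyl 4-aryl flavan bis-MOM ether
Conditions: BnBr, K2CO3, DMF, rt
Reagents that add atoms: benzyl bromide, BrCc1ccccc1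
Why: Williamson benzylation of the two remaining phenols, so that only the two secondary hydroxyls are acylated in step 19.

Step 18
Reactants: 25 5,7-di-O-benzyl 4-aryl flavan bis-MOM ether
Product: 27 perbenzylated 8'-bromo dimer 3,3'-diol, via bis(bromomethyl) ether 26 (not isolated)
Conditions: Me2BBr, CH2Cl2, −78 °C; then aq. NaHCO3/THF
Reagents that add atoms: none
Why: Lewis-acid cleavage of both MOM acetals by bromodimethylborane through the bromomethyl ethers, which hydrolyse on bicarbonate work-up; at −78 °C aryl benzyl ethers, the aryl bromide and the interflavan bond are left alone.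

Step 19
Reactants: 27 perbenzylated 8'-bromo dimer 3,3'-diol
Product: 28 perbenzylated 8'-bromo dimer 3,3'-di-O-(tri-O-benzylgallate)
Conditions: 3,4,5-tris(benzyloxy)benzoyl chloride, Et3N, DMAP, CH2Cl2, rt
Reagents that add atoms: 3,4,5-tris(benzyloxy)benzoyl chloride, O=C(Cl)c1cc(OCc2ccccc2)c(OCc2ccccc2)c(OCc2ccccc2)c1
Why: DMAP-catalysed acylation of both secondary alcohols with the acid chloride, the usual way to 3-O-gallates of benzylated flavan-3-ols.

Step 20
Reactants: 28 perbenzylated 8'-bromo dimer digallate
Product: 29 CNP0169607.1 (epiafzelechin 3-O-gallate-(4β→6)-epicatechin 3-O-gallate)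
Conditions: H2 (1 atm), Pd(OH)2/C, NaOAc, THF/MeOH, rt
Reagents that add atoms: none
Why: Palladium-catalysed hydrogenolysis cleaves all thirteen benzyl ethers and reduces the C8' bromide in one operation; sodium acetate buffers the HBr so that the interflavan bond and the esters survive.

## Compound list

1 | (−)-epicatechin | O[C@@H]1Cc2c(O)cc(O)cc2O[C@@H]1c1ccc(O)c(O)c1 | starting material
2 | 5,7,3',4'-tetra-O-benzylepicatechin | O[C@@H]1Cc2c(OCc9ccccc9)cc(OCc9ccccc9)cc2O[C@@H]1c7ccc(OCc9ccccc9)c(OCc9ccccc9)c7 | intermediate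
3 | 8-bromo-5,7,3',4'-tetra-O-benzylepicatechin | O[C@@H]1Cc2c(OCc9ccccc9)cc(OCc9ccccc9)c(Br)c2O[C@@H]1c7ccc(OCc9ccccc9)c(OCc9ccccc9)c7 | intermediate
4 | 8-bromo-5,7,3',4'-tetra-O-benzyl-3-O-(methoxymethyl)epicatechin | COCO[C@@H]1Cc2c(OCc9ccccc9)cc(OCc9ccccc9)c(Br)c2O[C@@H]1c7ccc(OCc9ccccc9)c(OCc9ccccc9)c7 | intermediate
5 | 8-bromo-6-iodo-5,7,3',4'-tetra-O-benzyl-3-O-(methoxymethyl)epicatechin | COCO[C@@H]1Cc2c(OCc9ccccc9)c(I)c(OCc9ccccc9)c(Br)c2O[C@@H]1c7ccc(OCc9ccccc9)c(OCc9ccccc9)c7 | intermediate
6 | 4-benzyloxybenzaldehyde | O=Cc1ccc(OCc9ccccc9)cc1 | starting material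
7 | diisopinocampheylborinate ester of 8 | C=C[C@@H](OCOC)[C@H](OB([C@@H]1C[C@@H]2C[C@H]([C@H]1C)C2(C)C)[C@@H]1C[C@@H]2C[C@H]([C@H]1C)C2(C)C)c6ccc(OCc9ccccc9)cc6 | intermediate (not isolated)
8 | (1R,2R)-1-(4-benzyloxyphenyl)-2-(methoxymethoxy)but-3-en-1-ol | C=C[C@@H](OCOC)[C@H](O)c6ccc(OCc9ccccc9)cc6 | intermediate
9 | (1R,2R)-1-(4-benzyloxyphenyl)-2-(methoxymethoxy)but-3-enyl acrylate | C=C[C@@H](OCOC)[C@H](OC(=O)C=C)c6ccc(OCc9ccccc9)cc6 | intermediate
10 | (5R,6R)-6-(4-benzyloxyphenyl)-5-(methoxymethoxy)-5,6-dihydro-2H-pyran-2-one | COCO[C@@H]1C=CC(=O)O[C@@H]1c6ccc(OCc9ccccc9)cc6 | intermediate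
11 | C6 arylmagnesium chloride of the protected 8-bromoepicatechin | COCO[C@@H]1Cc2c(OCc9ccccc9)c([Mg]Cl)c(OCc9ccccc9)c(Br)c2O[C@@H]1c7ccc(OCc9ccccc9)c(OCc9ccccc9)c7 | intermediate (not isolated)
12 | trimethylsilyl ketene acetal of lactone 13 | COCO[C@@H]1[C@@H](c2c(OCc9ccccc9)c(Br)c3c(c2OCc9ccccc9)C[C@@H](OCOC)[C@@H](c7ccc(OCc9ccccc9)c(OCc9ccccc9)c7)O3)C=C(O[Si](C)(C)C)O[C@@H]1c6ccc(OCc9ccccc9)cc6 | intermediate (not isolated)
13 | (4R,5R,6R)-4-aryl-5-(methoxymethoxy)-6-(4-benzyloxyphenyl)tetrahydropyran-2-one | COCO[C@@H]1[C@@H](c2c(OCc9ccccc9)c(Br)c3c(c2OCc9ccccc9)C[C@@H](OCOC)[C@@H](c7ccc(OCc9ccccc9)c(OCc9ccccc9)c7)O3)CC(=O)O[C@@H]1c6ccc(OCc9ccccc9)cc6 | intermediate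
14 | syn-hydroxy Weinreb amide | CON(C)C(=O)C[C@H](c2c(OCc9ccccc9)c(Br)c3c(c2OCc9ccccc9)C[C@@H](OCOC)[C@@H](c7ccc(OCc9ccccc9)c(OCc9ccccc9)c7)O3)[C@@H](OCOC)[C@H](O)c6ccc(OCc9ccccc9)cc6 | intermediate
15 | C2 aryl ketone Weinreb amide | CON(C)C(=O)C[C@H](c2c(OCc9ccccc9)c(Br)c3c(c2OCc9ccccc9)C[C@@H](OCOC)[C@@H](c7ccc(OCc9ccccc9)c(OCc9ccccc9)c7)O3)[C@@H](OCOC)C(=O)c6ccc(OCc9ccccc9)cc6 | intermediate
16 | anti-hydroxy Weinreb amide (C2 epimer of 14) | CON(C)C(=O)C[C@H](c2c(OCc9ccccc9)c(Br)c3c(c2OCc9ccccc9)C[C@@H](OCOC)[C@@H](c7ccc(OCc9ccccc9)c(OCc9ccccc9)c7)O3)[C@@H](OCOC)[C@@H](O)c6ccc(OCc9ccccc9)cc6 | intermediate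
17 | C2-O-TBS Weinreb amide | CON(C)C(=O)C[C@H](c2c(OCc9ccccc9)c(Br)c3c(c2OCc9ccccc9)C[C@@H](OCOC)[C@@H](c7ccc(OCc9ccccc9)c(OCc9ccccc9)c7)O3)[C@@H](OCOC)[C@@H](O[Si](C)(C)C(C)(C)C)c6ccc(OCc9ccccc9)cc6 | intermediate
18 | methyl acetoacetate | COC(=O)CC(C)=O | starting material
19 | dilithium dienolate (dianion) of methyl acetoacetate | [Li+].[Li+].COC([O-])=CC(=C)[O-] | intermediate (not isolated)
20 | methyl 3,5-dioxoalkanoate (Claisen precursor) | COC(=O)CC(=O)CC(=O)C[C@H](c2c(OCc9ccccc9)c(Br)c3c(c2OCc9ccccc9)C[C@@H](OCOC)[C@@H](c7ccc(OCc9ccccc9)c(OCc9ccccc9)c7)O3)[C@@H](OCOC)[C@@H](O[Si](C)(C)C(C)(C)C)c6ccc(OCc9ccccc9)cc6 | intermediate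
21 | 2-substituted cyclohexane-1,3,5-trione | O=C1CC(=O)CC(=O)C1[C@H](c2c(OCc9ccccc9)c(Br)c3c(c2OCc9ccccc9)C[C@@H](OCOC)[C@@H](c7ccc(OCc9ccccc9)c(OCc9ccccc9)c7)O3)[C@@H](OCOC)[C@@H](O[Si](C)(C)C(C)(C)C)c6ccc(OCc9ccccc9)cc6 | intermediate (not isolated)
22 | 2-substituted phloroglucinol, C2–OTBS (Claisen product) | Oc4cc(O)cc(O)c4[C@H](c2c(OCc9ccccc9)c(Br)c3c(c2OCc9ccccc9)C[C@@H](OCOC)[C@@H](c7ccc(OCc9ccccc9)c(OCc9ccccc9)c7)O3)[C@@H](OCOC)[C@@H](O[Si](C)(C)C(C)(C)C)c6ccc(OCc9ccccc9)cc6 | intermediate
23 | 2-substituted phloroglucinol, free anti C2–OH | Oc4cc(O)cc(O)c4[C@H](c2c(OCc9ccccc9)c(Br)c3c(c2OCc9ccccc9)C[C@@H](OCOC)[C@@H](c7ccc(OCc9ccccc9)c(OCc9ccccc9)c7)O3)[C@@H](OCOC)[C@@H](O)c6ccc(OCc9ccccc9)cc6 | intermediate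
24 | 4-aryl flavan, free 5,7-OH, 3-OMOM | COCO[C@@H]1[C@@H](c2c(OCc9ccccc9)c(Br)c3c(c2OCc9ccccc9)C[C@@H](OCOC)[C@@H](c7ccc(OCc9ccccc9)c(OCc9ccccc9)c7)O3)c4c(O)cc(O)cc4O[C@@H]1c6ccc(OCc9ccccc9)cc6 | intermediate
25 | 5,7-di-O-benzyl 4-aryl flavan bis-MOM ether | COCO[C@@H]1[C@@H](c2c(OCc9ccccc9)c(Br)c3c(c2OCc9ccccc9)C[C@@H](OCOC)[C@@H](c7ccc(OCc9ccccc9)c(OCc9ccccc9)c7)O3)c4c(OCc9ccccc9)cc(OCc9ccccc9)cc4O[C@@H]1c6ccc(OCc9ccccc9)cc6 | intermediate
26 | 3,3'-bis(bromomethyl) ether | BrCO[C@@H]1[C@@H](c2c(OCc9ccccc9)c(Br)c3c(c2OCc9ccccc9)C[C@@H](OCBr)[C@@H](c7ccc(OCc9ccccc9)c(OCc9ccccc9)c7)O3)c4c(OCc9ccccc9)cc(OCc9ccccc9)cc4O[C@@H]1c6ccc(OCc9ccccc9)cc6 | intermediate (not isolated)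
27 | perbenzylated 8'-bromo dimer 3,3'-diol | O[C@@H]1[C@@H](c2c(OCc9ccccc9)c(Br)c3c(c2OCc9ccccc9)C[C@@H](O)[C@@H](c7ccc(OCc9ccccc9)c(OCc9ccccc9)c7)O3)c4c(OCc9ccccc9)cc(OCc9ccccc9)cc4O[C@@H]1c6ccc(OCc9ccccc9)cc6 | intermediate
28 | perbenzylated 8'-bromo dimer 3,3'-digallate | O=C(O[C@@H]1[C@@H](c2c(OCc9ccccc9)c(Br)c3c(c2OCc9ccccc9)C[C@@H](OC(=O)c5cc(OCc9ccccc9)c(OCc9ccccc9)c(OCc9ccccc9)c5)[C@@H](c7ccc(OCc9ccccc9)c(OCc9ccccc9)c7)O3)c4c(OCc9ccccc9)cc(OCc9ccccc9)cc4O[C@@H]1c6ccc(OCc9ccccc9)cc6)c8cc(OCc9ccccc9)c(OCc9ccccc9)c(OCc9ccccc9)c8 | intermediate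
29 | CNP0169607.1 | O=C(O[C@@H]1[C@@H](c2c(O)cc3c(c2O)C[C@@H](OC(=O)c2cc(O)c(O)c(O)c2)[C@@H](c2ccc(O)c(O)c2)O3)c2c(O)cc(O)cc2O[C@@H]1c1ccc(O)cc1)c1cc(O)c(O)c(O)c1 | target

## Step count and risks

Total: 20 steps. Longest linear sequence: 17 steps (1 → 29 through steps 1–4 and 8–20); the branch from 6 is 16 steps.

**Step 14 (key step).** The substrate may rest as the unreactive bis-enolate, in which the ester is enolised. Closure through the singly activated C4a methylene may then be so slow that lactonisation to the pyrone or thermal degradation takes over. Fallback: give C4a a second, traceless activating group so that the closure becomes the doubly activated Claisen of tetraketide models. Setting out from 17, the amide enolate (LiN(i-Pr)2) is C-acetoacetylated with diketene to the C4a-acetoacetyl Weinreb amide F1. The terminal methyl of its trianion is carboxylated with dimethyl carbonate to the C4a-branched 3,5-dioxo ester F2. NaOMe in MeOH then closes C4a onto C8a under mild conditions, and the quaternary carboxamide is lost by retro-Claisen cleavage as the ring aromatises. The path rejoins the route at 22.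

**Step 8.** Transfer of the very hindered di-ortho-benzyloxyaryl group from copper may be slow, so protonation of the Grignard reagent or 1,2-addition to the lactone could compete. Fallback: reverse the polarity. Setting out from 4 (C6–H free, C8 blocked) and 10, a Lewis acid such as Sc(OTf)3 promotes Friedel–Crafts conjugate addition of the arene to the unsaturated lactone, again anti to both ring substituents. The path returns at 13 without new intermediates.

**Step 16.** The activated para-benzyloxybenzylic C2 may ionise, or the neighbouring MOM oxygen may participate. Either erodes the inversion and favours the more stable 2,3-trans ring. Fallback: the orthoformate closure known for flavan-3-ols. Setting out from 23, both acetals are cleaved (Me2BBr, −78 °C) to the hexahydroxy compound F3. Triethyl orthoformate with pyridinium tosylate forms the cyclic orthoformate of the anti 2,3-diol; its dioxolanylium ion is opened at C2 by the ortho phenol with inversion, giving the 2,3-cis flavan 3-O-formate F4. Methanolysis (K2CO3, MeOH) gives the diol-diphenol F5, and benzylation of its two phenols (BnBr, K2CO3) returns the route at 27.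

**Step 11.** If chelation by the MOM oxygen is incomplete, hydride delivery loses its facial bias and 14 is regenerated. Fallback: invert C2 by substitution instead of reduction. Setting out from 13, LiOH gives the hydroxy acid F6. Mitsunobu lactonisation (PPh3, DIAD) recloses the δ-lactone with inversion at C2 to the all-equatorial lactone F7, which is also the thermodynamically favoured epimer. Aminolysis as in step 9 returns the route at 16.

**Step 20.** Reduction of the hindered aryl bromide may lag behind debenzylation, and bromide or HBr may poison the catalyst or cleave the interflavan bond of the free polyphenol. Fallback: separate the two reductions. Setting out from 28, radical debromination (Bu3SnH, AIBN, toluene, 80 °C) gives the bromine-free perbenzylated digallate F8, which is then hydrogenolysed without any halide present to 29.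

## Further compounds

F1 | step 14 | C4a-acetoacetyl Weinreb amide | CON(C)C(=O)C(C(=O)CC(C)=O)[C@H](c2c(OCc9ccccc9)c(Br)c3c(c2OCc9ccccc9)C[C@@H](OCOC)[C@@H](c7ccc(OCc9ccccc9)c(OCc9ccccc9)c7)O3)[C@@H](OCOC)[C@@H](O[Si](C)(C)C(C)(C)C)c6ccc(OCc9ccccc9)cc6
F2 | step 14 | C4a-branched 3,5-dioxo ester (carboxamide at C4a) | CON(C)C(=O)C(C(=O)CC(=O)CC(=O)OC)[C@H](c2c(OCc9ccccc9)c(Br)c3c(c2OCc9ccccc9)C[C@@H](OCOC)[C@@H](c7ccc(OCc9ccccc9)c(OCc9ccccc9)c7)O3)[C@@H](OCOC)[C@@H](O[Si](C)(C)C(C)(C)C)c6ccc(OCc9ccccc9)cc6
F0 | step 8 | none | none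
F3 | step 16 | hexahydroxy compound (anti 2,3-diol, free 3'-OH, phloroglucinol) | Oc4cc(O)cc(O)c4[C@H](c2c(OCc9ccccc9)c(Br)c3c(c2OCc9ccccc9)C[C@@H](O)[C@@H](c7ccc(OCc9ccccc9)c(OCc9ccccc9)c7)O3)[C@@H](O)[C@@H](O)c6ccc(OCc9ccccc9)cc6
F4 | step 16 | 2,3-cis flavan 3-O-formate | O=CO[C@@H]1[C@@H](c2c(OCc9ccccc9)c(Br)c3c(c2OCc9ccccc9)C[C@@H](O)[C@@H](c7ccc(OCc9ccccc9)c(OCc9ccccc9)c7)O3)c4c(O)cc(O)cc4O[C@@H]1c6ccc(OCc9ccccc9)cc6
F5 | step 16 | diol-diphenol flavan | O[C@@H]1[C@@H](c2c(OCc9ccccc9)c(Br)c3c(c2OCc9ccccc9)C[C@@H](O)[C@@H](c7ccc(OCc9ccccc9)c(OCc9ccccc9)c7)O3)c4c(O)cc(O)cc4O[C@@H]1c6ccc(OCc9ccccc9)cc6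
F6 | step 11 | syn-hydroxy acid | OC(=O)C[C@H](c2c(OCc9ccccc9)c(Br)c3c(c2OCc9ccccc9)C[C@@H](OCOC)[C@@H](c7ccc(OCc9ccccc9)c(OCc9ccccc9)c7)O3)[C@@H](OCOC)[C@H](O)c6ccc(OCc9ccccc9)cc6
F7 | step 11 | C6-epimeric (all-equatorial) lactone | COCO[C@@H]1[C@@H](c2c(OCc9ccccc9)c(Br)c3c(c2OCc9ccccc9)C[C@@H](OCOC)[C@@H](c7ccc(OCc9ccccc9)c(OCc9ccccc9)c7)O3)CC(=O)O[C@H]1c6ccc(OCc9ccccc9)cc6
F8 | step 20 | bromine-free perbenzylated digallate | O=C(O[C@@H]1[C@@H](c2c(OCc9ccccc9)cc3c(c2OCc9ccccc9)C[C@@H](OC(=O)c5cc(OCc9ccccc9)c(OCc9ccccc9)c(OCc9ccccc9)c5)[C@@H](c7ccc(OCc9ccccc9)c(OCc9ccccc9)c7)O3)c4c(OCc9ccccc9)cc(OCc9ccccc9)cc4O[C@@H]1c6ccc(OCc9ccccc9)cc6)c8cc(OCc9ccccc9)c(OCc9ccccc9)c(OCc9ccccc9)c8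
A1 | alternative 1 | benzyl-protected dimer with upper gallate and free C3' hydroxyl | O=C(O[C@@H]1[C@@H](c2c(OCc9ccccc9)cc3c(c2OCc9ccccc9)C[C@@H](O)[C@@H](c7ccc(OCc9ccccc9)c(OCc9ccccc9)c7)O3)c4c(OCc9ccccc9)cc(OCc9ccccc9)cc4O[C@@H]1c6ccc(OCc9ccccc9)cc6)c8cc(OCc9ccccc9)c(OCc9ccccc9)c(OCc9ccccc9)c8
A2 | alternative 2 | dimer with new lower ring A, free C5' phenol and C7' silyl ether | CC(C)(C)[Si](C)(C)O[C@@H]1[C@@H](c2c(O[Si](C(C)C)(C(C)C)C(C)C)cc3c(c2O)C[C@@H](O[Si](C)(C)C(C)(C)C)[C@@H](c7ccc(OCc9ccccc9)c(OCc9ccccc9)c7)O3)c4c(OCc9ccccc9)cc(OCc9ccccc9)cc4O[C@@H]1c6ccc(OCc9ccccc9)cc6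
A3 | alternative 3 | dimer whose lower unit is a 2-aryl-2H-chromene (both C2' epimers) | CC(C)(C)[Si](C)(C)O[C@@H]1[C@@H](c2c(OCc9ccccc9)cc3c(c2OCc9ccccc9)C=CC(c7ccc(OCc9ccccc9)c(OCc9ccccc9)c7)O3)c4c(OCc9ccccc9)cc(OCc9ccccc9)cc4O[C@@H]1c6ccc(OCc9ccccc9)cc6
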